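A fraction of the charge per day is the unit I reckon in, for this flask is a balance of the solid substrate: the gas is held at 200 mM, while the charge of 1.8 M is not renewed, so I take solid substrate as the limiting reagent.

| setting | north-west | flask |
|---|---|---|
| solid substrate | 1.8 M | 1.8 M |
| gas | 200 mM (held) | 200 mM (held) |
| remark | the very flask that is asked about, followed so far |  |
| time |  | 15 d |

north-west run (percent of the solid substrate charged)

| time / d | isomer of the product A / % | target / % |
|---|---|---|
| 0.250 | 3.5 | 5.2 |
| 0.333 | 5.0 | 4.6 |
| 0.500 | 9.3 | 5.3 |
| 0.833 | 15.8 | 6.3 |
| 1.25 | 23.8 | 6.4 |
| 2.08 | 40.3 | 5.0 |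
| 3.00 | 42.7 | 1.2 |

(scatter of a reading: 1 percentage point)

- as a solid, counted per litre of solution: solid substrate
- at the start none of partner is dissolved
- steps thought possible: starting material + partner <-> target; starting material + partner <-> isomer of the product A; gas <-> partner; solid substrate <-> starting material; target <-> isomer of the product B
- at the start none of the solid substrate is in solution

1. ratio of isomer of the product A to target at 5.0 h
2. ratio of isomer of the product A to target at 40 h
3. ratio of isomer of the product A to target at 15 d
4. which of isomer of the product A and target there is more of at 15 d

In the readings of this flask isomer of the product A averages 0.140 d⁻¹ up to 0.250 d. From 0.333 d to 2.08 d it rises steadily at 0.202 d⁻¹, a factor 1.44 above that start. Over the last interval it gains 0.0261 d⁻¹, a factor 7.74 below the steady rate. I read this as a rate that holds and then breaks, not one that fades.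

At its steady rate isomer of the product A reaches the 42.7 % of the last reading after 2.11 d. I call this the charge life, my estimate of the time for which the solid substrate feeds the flask at full rate. My balance then has the charge leaving the solid at 0.474 d⁻¹, of which 0.272 d⁻¹ bypasses isomer of the product A. So in this flask 5.0 h and 40 h fall within the charge life and 15 d lies beyond it. I expect isomer of the product A to lead at the end, as it does in the last reading, 42.7 % against 1.2 % of target.

The forecast gives 0.65, 5.3 and 60, with isomer of the product A ahead, reckoning “so the solid runs out near 2.1 d”.

The flask gives 0.711, 4.35 and 28.7, with isomer of the product A ahead at 15 d, at 47.6 % against 1.66 % of target.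

    starting material + partner ⇌ target (K = 16.0 M⁻¹, k = 2.60 M⁻¹ h⁻¹)
    starting material + partner ⇌ isomer of the product A (K = 560 M⁻¹, k = 1.00 M⁻¹ h⁻¹)
    gas ⇌ partner, rate k3*(csat - [partner]) (kL = 15.0 h⁻¹)
    solid substrate ⇌ starting material, rate k4*(cs4 - [starting material]) while solid is left; crystals form when [starting material] > cs4 (solubility = 0.270 M, k = 0.200 h⁻¹)
    target ⇌ isomer of the product B (K = 29.0, k = 0.190 h⁻¹)

The forecast and the flask part at 15 d, where the forecast's ratio is twice the flask's. In this flask solid substrate stands at 22.4 % at 1.50 d and at 0 % at 7.50 d. At the flow of the charge life the 22.4 % lasts a further 0.473 d beyond 1.50 d, and target is highest at 1.95 d, inside the charge life.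

In the neighbour flask with 0.72 M of solid substrate, the same feed per litre gives a charge life of 0.845 d, later than 5.0 h but earlier than 40 h. The computed ratios of that neighbour flask are 0.711 at 5.0 h and 20.4 at 40 h.

(The readings stem from a simulated flask for substances that don't exist; the scatter is artificial.)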